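**Plan**

- Numbering (kept for all intermediates): C1 (isopropenyl), C4 (Me), C5 (OAc), C8 (Me), C10 (C=O), C12 (Me), C13 (OAc), C14. The oxygen-bearing carbons C5 and C10 are joined through C6–C9 with the C8 methyl; this 1,6-dioxygenated unit in the 14-membered ring is the retron of an oxy-Cope rearrangement of a ten-membered ring in which C5 is bonded to C10.
- Retrosynthesis: remove the acetates and the C5 carbinol hydrogen and mask C10 as its methyl enol ether; cut C7–C8 while joining C5–C10 (14- to 10-membered ring); then cut C10–propenyl, C5–vinyl, C5–C10 (acyloin), C3–C4 (imide alkylation), C10–C11 (Arndt–Eistert), C12–C13 (aldol) and C1–isopropenyl (conjugate addition).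
- Forward: lactone, open chain C13…C3, aldol, one-carbon homologation, alkylation to the C5…C10 diester; the Rühlmann cyclisation closes the ten-membered ring and the anionic oxy-Cope rearrangement expands it to the 14-membered ring.
- Stereochemistry: C1 from the BINAP–rhodium catalyst; C12/C13 and C4 from one oxazolidinone auxiliary; the C10 carbinol from an oxazaborolidine reduction, relayed to C5 by chelation and back to quaternary C10 by a Felkin–Anh addition; C8 by chirality transfer through the chair transition state; C5–OH by Felkin–Anh reduction.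

Key step: step 21

Assumption: the BINAP–rhodium catalyst is taken to add the alkenyl group to the unsaturated lactone with the same facial sense as to cyclic enones, so that (S)-BINAP should give the (S)-lactone.
Assumption: in the oxazaborolidine reduction the acyl side of C10 is taken as the larger substituent, so that the (S)-catalyst should give the (10R)-carbinol; the antipodal ligand or catalyst would be used if either sense were reversed.
Assumption: the enediol ether from the acyloin step is drawn ring-cis; its geometry is erased in the next step.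

**Route**

Step 1
Reactants: 1 5,6-dihydro-2H-pyran-2-one; 2 potassium trifluoro(prop-1-en-2-yl)borate
Product: 3 (S)-4-(prop-1-en-2-yl)oxan-2-one
Conditions: [Rh(cod)2]BF4 (3 mol %), (S)-BINAP (3.3 mol %), toluene/H2O, 100 °C
Reagents that add atoms: none
Why: Rhodium-catalysed asymmetric conjugate addition of an alkenylboron reagent (Hayashi–Miyaura reaction) to the cyclic enoate; the BINAP-bound alkenylrhodium species selects one enantioface and so sets C1 as S.

Step 2
Reactants: 3 (S)-4-(prop-1-en-2-yl)oxan-2-one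
Product: 4 (S)-5-hydroxy-N-methoxy-N-methyl-3-(prop-1-en-2-yl)pentanamide
Conditions: MeNH(OMe)·HCl, AlMe3, CH2Cl2, 0 °C to rt
Reagents that add atoms: N,O-dimethylhydroxylamine hydrochloride, CNOC.Cl
Why: Aluminium amide aminolysis of the lactone (Weinreb amide formation) opens the ring and tells the two arms at C1 apart, C13 as an amide and C3 as a primary alcohol.

Step 3
Reactants: 4 hydroxy Weinreb amide
Product: 5 (S)-5-[(tert-butyldimethylsilyl)oxy]-N-methoxy-N-methyl-3-(prop-1-en-2-yl)pentanamide
Conditions: t-BuMe2SiCl, imidazole, DMF, rt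
Reagents that add atoms: tert-butyldimethylsilyl chloride, CC(C)(C)[Si](C)(C)Cl
Why: Imidazole-promoted silylation of the primary alcohol prevents relactonisation and protects C3–OH through the aldol and homologation steps.

Step 4
Reactants: 5 silyloxy Weinreb amide
Product: 6 (S)-5-[(tert-butyldimethylsilyl)oxy]-3-(prop-1-en-2-yl)pentanal
Conditions: i-Bu2AlH, THF, −78 °C; aq. potassium sodium tartrate
Reagents that add atoms: none
Why: Weinreb amide reduction: the chelated tetrahedral aluminium intermediate survives until work-up, so the reduction stops at the C13 aldehyde.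

Step 5
Reactants: 6 aldehyde; 7 (S)-4-benzyl-3-propionyloxazolidin-2-one
Product: 9 (S)-4-benzyl-3-[(2S,3R,5S)-7-[(tert-butyldimethylsilyl)oxy]-3-hydroxy-2-methyl-5-(prop-1-en-2-yl)heptanoyl]oxazolidin-2-one, via dibutylboron (Z)-enolate of the imide 8 (not isolated)
Conditions: 7, n-Bu2BOTf, i-Pr2NEt, CH2Cl2, −78 to 0 °C; then 6, −78 to 0 °C; H2O2, MeOH, pH 7 buffer, 0 °C
Reagents that add atoms: none
Why: Evans syn aldol reaction: the (Z)-boron enolate adds through a closed chair (Zimmerman–Traxler) transition state on the face dictated by the auxiliary, which sets C12 and C13 (both R in the target) with methyl and hydroxyl syn, the C1 centre being too remote to interfere.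

Step 6
Reactants: 9 aldol adduct
Product: 10 (S)-4-benzyl-3-[(2S,3R,5S)-3,7-bis[(tert-butyldimethylsilyl)oxy]-2-methyl-5-(prop-1-en-2-yl)heptanoyl]oxazolidin-2-one
Conditions: t-BuMe2SiOTf, 2,6-lutidine, CH2Cl2, −78 to 0 °C
Reagents that add atoms: tert-butyldimethylsilyl triflate, CC(C)(C)[Si](C)(C)OS(=O)(=O)C(F)(F)F
Why: Silyl triflate silylation caps the hindered secondary C13 alcohol, which blocks retro-aldol cleavage and carries the C13 oxygen to the end of the route.

Step 7
Reactants: 10 bis-silyl imide
Product: 12 (2S,3R,5S)-3,7-bis[(tert-butyldimethylsilyl)oxy]-2-methyl-5-(prop-1-en-2-yl)heptanoic acid, via peroxy acid 11 (not isolated)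
Conditions: LiOH, H2O2, THF/H2O, 0 °C; then Na2SO3; then 1 M HCl to pH 3
Reagents that add atoms: hydrogen peroxide, OO
Why: Hydroperoxide cleavage of the acyl oxazolidinone attacks only the exocyclic carbonyl, the peroxy acid is reduced by sulfite while still a salt, C12 is not epimerised and the auxiliary is recovered.

Step 8
Reactants: 12 acid
Product: 14 (3S,4R,6S)-4,8-bis[(tert-butyldimethylsilyl)oxy]-1-diazo-3-methyl-6-(prop-1-en-2-yl)octan-2-one, via isobutyl carbonic anhydride 13 (not isolated)
Conditions: i-BuOCOCl, Et3N, THF, −20 °C; then CH2N2, Et2O, 0 °C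
Reagents that add atoms: diazomethane, C=[N+]=[N-]
Why: First stage of the Arndt–Eistert homologation: the mixed anhydride acylates diazomethane under conditions that leave the silyl ethers, the alkene and the α-stereocentre untouched.

Step 9
Reactants: 14 diazoketone
Product: 16 methyl (3R,4R,6S)-4,8-bis[(tert-butyldimethylsilyl)oxy]-3-methyl-6-(prop-1-en-2-yl)octanoate, via ketene 15 (not isolated)
Conditions: PhCO2Ag (10 mol %), Et3N, MeOH, rt, dark
Reagents that add atoms: methanol, CO
Why: Wolff rearrangement: C12 migrates with retention to the carbene carbon and methanol traps the ketene, so that C11 is inserted and C10 appears as the methyl ester.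

Step 10
Reactants: 16 bis-silyl ester
Product: 17 methyl (3R,4R,6S)-4-[(tert-butyldimethylsilyl)oxy]-8-hydroxy-3-methyl-6-(prop-1-en-2-yl)octanoate
Conditions: HF·pyridine, pyridine, THF, 0 °C
Reagents that add atoms: none
Why: Selective desilylation: buffered fluoride cleaves the unhindered primary silyl ether at C3 much faster than the secondary one at C13, which is flanked by the C12 methyl group.

Step 11
Reactants: 17 hydroxy ester; 7 (S)-4-benzyl-3-propionyloxazolidin-2-one
Product: 20 (S)-4-benzyl-3-[(2R,5S,7R,8R)-7-[(tert-butyldimethylsilyl)oxy]-10-methoxy-2,8-dimethyl-10-oxo-5-(prop-1-en-2-yl)decanoyl]oxazolidin-2-one, via primary triflate 18 (not isolated), via sodium (Z)-enolate of the imide 19 (not isolated)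
Conditions: 17, Tf2O, 2,6-di-tert-butyl-4-methylpyridine, CH2Cl2, −78 °C; 7, NaN(SiMe3)2, THF, −78 °C; combine at −78 °C
Reagents that add atoms: none
Why: Evans alkylation: the chelated sodium (Z)-enolate is alkylated on the face away from the benzyl group, which sets C4 as R; the primary triflate is used because imide enolates react poorly with unactivated iodides, and the remote methyl ester is inert at −78 °C.

Step 12
Reactants: 20 alkylated imide
Product: 21 dimethyl (2R,5S,7R,8R)-7-[(tert-butyldimethylsilyl)oxy]-2,8-dimethyl-5-(prop-1-en-2-yl)decanedioate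
Conditions: MeMgBr, MeOH (forms MeOMgBr), CH2Cl2/MeOH, 0 °C
Reagents that add atoms: methanol, CO
Why: Transesterification with magnesium methoxide removes the auxiliary at the exocyclic carbonyl under conditions too weakly basic to epimerise C4.

Step 13
Reactants: 21 diester
Product: 22 ten-membered enediol bis(trimethylsilyl) ether (ring C1–C5 and C10–C14, C5=C10, 5,10-bis(trimethylsilyloxy), 13-OTBS, 4,12-dimethyl, 1-isopropenyl; 1S,4R,12R,13R)
Conditions: Na (dispersion), Me3SiCl, toluene, reflux, slow addition at high dilution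
Reagents that add atoms: chlorotrimethylsilane, C[Si](C)(C)Cl
Why: Rühlmann acyloin condensation: reductive coupling of the two esters on the sodium surface joins C5 to C10, the classical entry to ten-membered carbocycles, and the chlorosilane traps enediolate and methoxide so that Claisen condensation and epimerisation at C4 are suppressed.

Step 14
Reactants: 22 enediol bis-silyl ether
Product: 23 (1S,4R,12R,13R)-ten-membered 5,10-dione (13-OTBS)
Conditions: Br2 (1.0 equiv), CH2Cl2, −78 °C
Reagents that add atoms: none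
Why: Oxidation of an enediol bis-silyl ether to the 1,2-dione: the electron-rich dioxygenated alkene takes up one equivalent of bromine at −78 °C far faster than the isopropenyl group and loses two molecules of bromosilane.

Step 15
Reactants: 23 dione
Product: 24 (1S,4R,10R,12R,13R)-10-hydroxy-5-ketone (13-OTBS)
Conditions: (S)-2-methyl-CBS-oxazaborolidine (0.5 equiv), catecholborane (1.1 equiv), toluene, −78 °C; used crude
Reagents that add atoms: none
Why: Corey–Bakshi–Shibata reduction: the less hindered C10 carbonyl (next to CH2, not CHMe) is reduced first and the catalyst sets the carbinol as 10R; the ketol is carried on crude to avoid acyloin tautomerism.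

Step 16
Reactants: 24 hydroxy ketone; 25 vinylmagnesium bromide
Product: 26 (1S,4R,5S,10R,12R,13R)-5-vinyl-5,10-diol (13-OTBS)
Conditions: CH2=CHMgBr (3 equiv), THF/CH2Cl2, −78 °C
Reagents that add atoms: none
Why: Chelation-controlled Grignard addition (Cram chelate model): magnesium bridges the C10 alkoxide and the C5 carbonyl and vinyl enters from the side of the C10 hydrogen, away from ring carbon C11, which sets C5 as S, the sense that plain addition anti to the C4 methyl would not give.

Step 17
Reactants: 26 diol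
Product: 27 (1S,4R,5S,12R,13R)-5-hydroxy-5-vinyl-10-ketone (13-OTBS)
Conditions: SO3·pyridine, DMSO, i-Pr2NEt, CH2Cl2, 0 °C
Reagents that add atoms: none
Why: Parikh–Doering oxidation: only the secondary C10 alcohol can be oxidised, and the mild activated-DMSO conditions avoid glycol cleavage and α-ketol rearrangement of the tertiary allylic alcohol.

Step 18
Reactants: 27 ketol
Product: 28 5-O-triethylsilyl ether of 27
Conditions: Et3SiOTf, 2,6-lutidine, CH2Cl2, −78 °C
Reagents that add atoms: triethylsilyl triflate, CC[Si](CC)(CC)OS(=O)(=O)C(F)(F)F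
Why: Silyl triflate silylation of the tertiary alcohol installs a bulky, non-chelating ether, the condition for a Felkin–Anh addition at C10 in the next step.

Step 19
Reactants: 28 silyloxy ketone; 29 (E)-1-bromoprop-1-ene
Product: 32 (1S,4R,5S,10R,12R,13R)-10-methoxy-10-[(E)-prop-1-enyl]-5-(triethylsilyloxy)-5-vinyl ten-membered ring (13-OTBS), via (E)-prop-1-enyllithium 30 (not isolated), via lithium C10 alkoxide 31 (not isolated)
Conditions: 29, t-BuLi (2 equiv), Et2O, −78 °C; add 28, −78 °C; then MeOTf, −78 to −20 °C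
Reagents that add atoms: methyl triflate, COS(=O)(=O)C(F)(F)F
Why: Felkin–Anh (polar, non-chelated) addition of an alkenyllithium made with retention by bromine–lithium exchange: the C5–OSi bond lies anti to the nucleophile, which passes the small vinyl group and not ring carbon C4, so that propenyl ends trans to vinyl (10R), and the alkoxide is methylated cold before the silyl group can migrate to it.

Step 20
Reactants: 32 silyl-protected methyl ether
Product: 33 (1S,4R,5S,10R,12R,13R)-10-methoxy-10-[(E)-prop-1-enyl]-5-vinyl ten-membered 5-ol (13-OTBS)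
Conditions: HF·pyridine, pyridine, THF, 0 °C
Reagents that add atoms: none
Why: Selective desilylation: the triethylsilyl ether is far more labile to buffered fluoride than the secondary tert-butyldimethylsilyl ether at C13, and the conditions are too mild to ionise the tertiary allylic alcohol.

Step 21
Reactants: 33 ten-membered carbinol
Product: 36 (1S,4R,8S,9Z,12R,13R)-14-membered 5-ketone with C9=C10 methyl enol ether (13-OTBS), via potassium alkoxide 34 (not isolated), via potassium C5 enolate 35 (not isolated)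
Conditions: KH, 18-crown-6, THF, 0 °C to rt; then AcOH, THF, −78 °C
Reagents that add atoms: none
Why: Anionic oxy-Cope rearrangement: the potassium alkoxide at C5 loosens the C5–C10 bond and the diene C7=C6–C5–C10–C9=C8 undergoes a [3,3]-sigmatropic shift in which C7–C8 forms as C5–C10 breaks, pulled forward by formation of the C5 enolate. The closest known reaction type is the four-carbon ring expansion of 1,2-dialkenylcycloalkanol potassium salts, including 4-alkoxy variants that deliver an enol ether beside the ketone. The 14-membered ring arises by this pericyclic expansion of the ten-membered ring, not by an end-to-end cyclisation, through a chair transition state that holds ring carbons C4 and C11 equatorial and both oxygens axial. C8 is the only new stereocentre and is set by chirality transfer from C5 (S) and C10 (R) through that chair with the methyl of the (E)-propenyl group equatorial, which gives 8S together with ring-trans geometry at the enolate and the enol ether. The step needs this chair to win over the flipped chair and the boats, and the trans placing of vinyl and propenyl secures it because no other arrangement keeps both ring bonds equatorial. The C10 methyl ether cannot become an alkoxide, so C5 (ketone) and C10 (enol ether) stay differentiated, and the cold acetic acid quench protonates the enolate at C6 without touching C4.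

Step 22
Reactants: 36 macrocyclic ketone
Product: 37 (1S,4R,5S,8S,9Z,12R,13R)-14-membered 5-ol with C9=C10 methyl enol ether (13-OTBS)
Conditions: LiBH(s-Bu)3, THF, −78 °C; then NaOH, H2O2, 0 °C
Reagents that add atoms: none
Why: Felkin–Anh reduction: the bulky hydride attacks the C5 carbonyl from the ring periphery anti to the C4 methyl, which gives the 5S alcohol, while the enol ether and the silyl ether are inert.

Step 23
Reactants: 37 alcohol
Product: 38 (1S,4R,5S,8S,12R,13R)-5,13-dihydroxy-4,8,12-trimethyl-1-(prop-1-en-2-yl)cyclotetradecan-10-one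
Conditions: aq. HF (48 %), MeCN, 0 °C to rt
Reagents that add atoms: water, O
Why: Acid hydrolysis of the methyl enol ether unveils the C10 ketone and the same aqueous HF removes the silyl ether at C13 (desilylation); C8 and C12 are β to the ketone and cannot epimerise.

Step 24
Reactants: 38 keto diol
Product: 39 (1S,4R,5S,8S,12R,13R)-5,13-diacetoxy-4,8,12-trimethyl-1-(prop-1-en-2-yl)cyclotetradecan-10-one (CNP0328624.1)
Conditions: Ac2O, pyridine, DMAP (cat.), CH2Cl2, rt
Reagents that add atoms: acetic anhydride, CC(=O)OC(C)=O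
Why: DMAP-catalysed acetylation of both secondary alcohols; the open hydroxy ketone is acetylated at C13 and is thereby drawn out of any hemiketal form.

**Compound list**

1 | 5,6-dihydro-2H-pyran-2-one | O=C1C=CCCO1 | starting material
2 | potassium trifluoro(prop-1-en-2-yl)borate | [K+].C=C(C)[B-](F)(F)F | starting material
3 | (S)-4-(prop-1-en-2-yl)oxan-2-one | C=C(C)[C@H]1CCOC(=O)C1 | intermediate
4 | (S)-5-hydroxy-N-methoxy-N-methyl-3-(prop-1-en-2-yl)pentanamide | CON(C)C(=O)C[C@@H](C(C)=C)CCO | intermediate
5 | (S)-5-[(tert-butyldimethylsilyl)oxy]-N-methoxy-N-methyl-3-(prop-1-en-2-yl)pentanamide | CON(C)C(=O)C[C@@H](C(C)=C)CCO[Si](C)(C)C(C)(C)C | intermediate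
6 | (S)-5-[(tert-butyldimethylsilyl)oxy]-3-(prop-1-en-2-yl)pentanal | O=CC[C@@H](C(C)=C)CCO[Si](C)(C)C(C)(C)C | intermediate
7 | (S)-4-benzyl-3-propionyloxazolidin-2-one | CCC(=O)N1[C@@H](Cc2ccccc2)COC1=O | starting material
8 | dibutylboron (Z)-enolate of 7 (formed in situ) | CCCCB(CCCC)O/C(=C\C)N1[C@@H](Cc2ccccc2)COC1=O | intermediate
9 | (S)-4-benzyl-3-[(2S,3R,5S)-7-[(tert-butyldimethylsilyl)oxy]-3-hydroxy-2-methyl-5-(prop-1-en-2-yl)heptanoyl]oxazolidin-2-one | O=C1OC[C@H](Cc2ccccc2)N1C(=O)[C@@H](C)[C@H](O)C[C@@H](C(C)=C)CCO[Si](C)(C)C(C)(C)C | intermediate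
10 | (S)-4-benzyl-3-[(2S,3R,5S)-3,7-bis[(tert-butyldimethylsilyl)oxy]-2-methyl-5-(prop-1-en-2-yl)heptanoyl]oxazolidin-2-one | O=C1OC[C@H](Cc2ccccc2)N1C(=O)[C@@H](C)[C@H](O[Si](C)(C)C(C)(C)C)C[C@@H](C(C)=C)CCO[Si](C)(C)C(C)(C)C | intermediate
11 | (2S,3R,5S)-3,7-bis[(tert-butyldimethylsilyl)oxy]-2-methyl-5-(prop-1-en-2-yl)heptaneperoxoic acid (formed in situ as its lithium salt) | OOC(=O)[C@@H](C)[C@H](O[Si](C)(C)C(C)(C)C)C[C@@H](C(C)=C)CCO[Si](C)(C)C(C)(C)C | intermediate
12 | (2S,3R,5S)-3,7-bis[(tert-butyldimethylsilyl)oxy]-2-methyl-5-(prop-1-en-2-yl)heptanoic acid | OC(=O)[C@@H](C)[C@H](O[Si](C)(C)C(C)(C)C)C[C@@H](C(C)=C)CCO[Si](C)(C)C(C)(C)C | intermediate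
13 | isobutyl carbonic anhydride of 12 (formed in situ) | CC(C)COC(=O)OC(=O)[C@@H](C)[C@H](O[Si](C)(C)C(C)(C)C)C[C@@H](C(C)=C)CCO[Si](C)(C)C(C)(C)C | intermediate
14 | (3S,4R,6S)-4,8-bis[(tert-butyldimethylsilyl)oxy]-1-diazo-3-methyl-6-(prop-1-en-2-yl)octan-2-one | [N-]=[N+]=CC(=O)[C@@H](C)[C@H](O[Si](C)(C)C(C)(C)C)C[C@@H](C(C)=C)CCO[Si](C)(C)C(C)(C)C | intermediate
15 | (3R,4R,6S)-4,8-bis[(tert-butyldimethylsilyl)oxy]-3-methyl-6-(prop-1-en-2-yl)oct-1-en-1-one, the ketene (formed in situ) | O=C=C[C@@H](C)[C@H](O[Si](C)(C)C(C)(C)C)C[C@@H](C(C)=C)CCO[Si](C)(C)C(C)(C)C | intermediate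
16 | methyl (3R,4R,6S)-4,8-bis[(tert-butyldimethylsilyl)oxy]-3-methyl-6-(prop-1-en-2-yl)octanoate | COC(=O)C[C@@H](C)[C@H](O[Si](C)(C)C(C)(C)C)C[C@@H](C(C)=C)CCO[Si](C)(C)C(C)(C)C | intermediate
17 | methyl (3R,4R,6S)-4-[(tert-butyldimethylsilyl)oxy]-8-hydroxy-3-methyl-6-(prop-1-en-2-yl)octanoate | COC(=O)C[C@@H](C)[C@H](O[Si](C)(C)C(C)(C)C)C[C@@H](C(C)=C)CCO | intermediate
18 | C8 trifluoromethanesulfonate of 17 (formed in situ) | COC(=O)C[C@@H](C)[C@H](O[Si](C)(C)C(C)(C)C)C[C@@H](C(C)=C)CCOS(=O)(=O)C(F)(F)F | intermediate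
19 | sodium (Z)-enolate of 7 (formed in situ) | C/C=C(\[O-])N1[C@@H](Cc2ccccc2)COC1=O.[Na+] | intermediate
20 | (S)-4-benzyl-3-[(2R,5S,7R,8R)-7-[(tert-butyldimethylsilyl)oxy]-10-methoxy-2,8-dimethyl-10-oxo-5-(prop-1-en-2-yl)decanoyl]oxazolidin-2-one | COC(=O)C[C@@H](C)[C@H](O[Si](C)(C)C(C)(C)C)C[C@@H](C(C)=C)CC[C@@H](C)C(=O)N1[C@@H](Cc2ccccc2)COC1=O | intermediate
21 | dimethyl (2R,5S,7R,8R)-7-[(tert-butyldimethylsilyl)oxy]-2,8-dimethyl-5-(prop-1-en-2-yl)decanedioate | COC(=O)C[C@@H](C)[C@H](O[Si](C)(C)C(C)(C)C)C[C@@H](C(C)=C)CC[C@@H](C)C(=O)OC | intermediate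
22 | ten-membered enediol bis(trimethylsilyl) ether: ring C1–C5, C10–C14, C5=C10, 5,10-bis(trimethylsilyloxy), 13-OTBS, 4,12-dimethyl, 1-isopropenyl; 1S,4R,12R,13R | C[Si](C)(C)O/C1=C(\O[Si](C)(C)C)C[C@@H](C)[C@H](O[Si](C)(C)C(C)(C)C)C[C@@H](C(C)=C)CC[C@H]1C | intermediate
23 | (1S,4R,12R,13R)-13-[(tert-butyldimethylsilyl)oxy]-4,12-dimethyl-1-isopropenyl ten-membered 5,10-dione | O=C1C(=O)C[C@@H](C)[C@H](O[Si](C)(C)C(C)(C)C)C[C@@H](C(C)=C)CC[C@H]1C | intermediate
24 | (1S,4R,10R,12R,13R)-10-hydroxy-5-ketone of the ten-membered ring (13-OTBS) | O=C1[C@H](O)C[C@@H](C)[C@H](O[Si](C)(C)C(C)(C)C)C[C@@H](C(C)=C)CC[C@H]1C | intermediate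
25 | vinylmagnesium bromide | C=C[Mg]Br | starting material
26 | (1S,4R,5S,10R,12R,13R)-5-vinyl-5,10-diol of the ten-membered ring (13-OTBS) | C=C[C@@]1(O)[C@H](O)C[C@@H](C)[C@H](O[Si](C)(C)C(C)(C)C)C[C@@H](C(C)=C)CC[C@H]1C | intermediate
27 | (1S,4R,5S,12R,13R)-5-hydroxy-5-vinyl-10-ketone of the ten-membered ring (13-OTBS) | C=C[C@@]1(O)C(=O)C[C@@H](C)[C@H](O[Si](C)(C)C(C)(C)C)C[C@@H](C(C)=C)CC[C@H]1C | intermediate
28 | 5-O-triethylsilyl ether of 27 | C=C[C@@]1(O[Si](CC)(CC)CC)C(=O)C[C@@H](C)[C@H](O[Si](C)(C)C(C)(C)C)C[C@@H](C(C)=C)CC[C@H]1C | intermediate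
29 | (E)-1-bromoprop-1-ene | C/C=C/Br | starting material
30 | (E)-prop-1-enyllithium (formed in situ) | C/C=C/[Li] | intermediate
31 | lithium C10 alkoxide of the propenyl adduct (formed in situ) | C/C=C/[C@]1(O[Li])C[C@@H](C)[C@H](O[Si](C)(C)C(C)(C)C)C[C@@H](C(C)=C)CC[C@@H](C)[C@@]1(O[Si](CC)(CC)CC)C=C | intermediate
32 | (1S,4R,5S,10R,12R,13R)-10-methoxy-10-[(E)-prop-1-enyl]-5-(triethylsilyloxy)-5-vinyl ten-membered ring (13-OTBS) | C/C=C/[C@]1(OC)C[C@@H](C)[C@H](O[Si](C)(C)C(C)(C)C)C[C@@H](C(C)=C)CC[C@@H](C)[C@@]1(O[Si](CC)(CC)CC)C=C | intermediate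
33 | (1S,4R,5S,10R,12R,13R)-10-methoxy-10-[(E)-prop-1-enyl]-5-vinyl ten-membered 5-ol (13-OTBS) | C/C=C/[C@]1(OC)C[C@@H](C)[C@H](O[Si](C)(C)C(C)(C)C)C[C@@H](C(C)=C)CC[C@@H](C)[C@@]1(O)C=C | intermediate
34 | potassium alkoxide of 33 (formed in situ) | C/C=C/[C@]1(OC)C[C@@H](C)[C@H](O[Si](C)(C)C(C)(C)C)C[C@@H](C(C)=C)CC[C@@H](C)[C@@]1([O-])C=C.[K+] | intermediate
35 | potassium C5(O)=C6 enolate of the 14-membered ring (formed in situ) | C=C(C)[C@H]1CC[C@@H](C)/C([O-])=C/C[C@H](C)/C=C(OC)/C[C@@H](C)[C@H](O[Si](C)(C)C(C)(C)C)C1.[K+] | intermediate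
36 | (1S,4R,8S,9Z,12R,13R)-14-membered 5-ketone with C9=C10 methyl enol ether (13-OTBS) | C=C(C)[C@H]1CC[C@@H](C)C(=O)CC[C@H](C)/C=C(OC)/C[C@@H](C)[C@H](O[Si](C)(C)C(C)(C)C)C1 | intermediate
37 | (1S,4R,5S,8S,9Z,12R,13R)-14-membered 5-ol with C9=C10 methyl enol ether (13-OTBS) | C=C(C)[C@H]1CC[C@@H](C)[C@@H](O)CC[C@H](C)/C=C(OC)/C[C@@H](C)[C@H](O[Si](C)(C)C(C)(C)C)C1 | intermediate
38 | (1S,4R,5S,8S,12R,13R)-5,13-dihydroxy-4,8,12-trimethyl-1-(prop-1-en-2-yl)cyclotetradecan-10-one | C=C(C)[C@H]1CC[C@@H](C)[C@@H](O)CC[C@H](C)CC(=O)C[C@@H](C)[C@H](O)C1 | intermediate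
39 | (1S,4R,5S,8S,12R,13R)-5,13-diacetoxy-4,8,12-trimethyl-1-(prop-1-en-2-yl)cyclotetradecan-10-one (CNP0328624.1) | C=C(C)[C@H]1CC[C@@H](C)[C@@H](OC(C)=O)CC[C@H](C)CC(=O)C[C@@H](C)[C@H](OC(C)=O)C1 | target

**Step count and risks**

Total steps: 24. Longest linear sequence: 24 steps (1 to 39).

Steps most likely to fail:

1. Step 19. The addition may show poor facial selectivity at C10 if the silyl ether does not fully prevent chelation, and the triethylsilyl group may migrate to the new alkoxide before methylation, so that the methyl group lands on the C5 oxygen.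

2. Step 21. A flipped chair or a boat transition state may compete and erode C8, the enolate may equilibrate and epimerise C4 before the quench, and the alkoxide may fragment. Fallback: a neutral thermal siloxy-Cope rearrangement, setting out from 32. Heating 32 in degassed decalin at about 210 °C in base-washed glassware should give the triethylsilyl enol ether F1 through the same chair. No enolate is formed, so C4 cannot epimerise, and the later, tighter transition state of the thermal reaction usually favours the chair more strongly. Selective cleavage of the silyl enol ether (n-Bu4NF, AcOH, THF, −78 °C) returns to the route at 36.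

3. Step 13. Intermolecular coupling and incomplete reduction on the sodium surface may outrun closure of the branched ten-membered ring. Fallback: an intramolecular pinacol coupling, setting out from 21. Reduction with i-Bu2AlH (CH2Cl2, −78 °C) gives the dialdehyde F2. Low-valent titanium (TiCl3(DME)1.5, Zn–Cu couple, DME, rt, slow addition) closes the ring to the 5,10-diol F3 as a mixture of diol isomers. Double Swern oxidation ((COCl)2, DMSO, Et3N, −78 °C) converges all isomers on dione 23.

**Further compounds**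

F1 | step 21 | (1S,4R,5Z,8S,9Z,12R,13R)-14-membered C5 triethylsilyl enol ether with C9=C10 methyl enol ether (13-OTBS) | C=C(C)[C@H]1CC[C@@H](C)/C(O[Si](CC)(CC)CC)=C/C[C@H](C)/C=C(OC)/C[C@@H](C)[C@H](O[Si](C)(C)C(C)(C)C)C1
F2 | step 13 | (2R,5S,7R,8R)-7-[(tert-butyldimethylsilyl)oxy]-2,8-dimethyl-5-(prop-1-en-2-yl)decanedial | O=CC[C@@H](C)[C@H](O[Si](C)(C)C(C)(C)C)C[C@@H](C(C)=C)CC[C@@H](C)C=O
F3 | step 13 | (1S,4R,12R,13R)-ten-membered 5,10-diol, mixture of isomers at C5 and C10 (13-OTBS) | OC1C(O)C[C@@H](C)[C@H](O[Si](C)(C)C(C)(C)C)C[C@@H](C(C)=C)CC[C@H]1C
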